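**Assumption:** the target is the 2,3‑trans (2R,3R) 3‑hydroxyflavanone exactly as in the SMILES (I assigned the CIP descriptors from the SMILES). All phenols are protected as MOM ethers.

## Retrosynthetic overview
1. The target comes from removal of three MOM groups from protected (2R,3R)‑3‑hydroxyflavanone **21**. Its pyranone ring is closed last: the free 2'‑OH opens a trans‑epoxide at the benzylic carbon (inversion there), and the epoxide oxygen becomes the 3‑OH.
2. The epoxy ketone **20** comes from a late C4a–C4 coupling of the A‑ring aryl‑bromophenol **8** (as its aryl‑lithium phenoxide) with the B‑ring epoxy Weinreb amide **19**.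
3. **19** comes from Sharpless asymmetric epoxidation of cinnamyl alcohol **16**, which sets both stereocentres. **16** comes from a Heck reaction of **13** with methyl acrylate. Both prenyl groups are made from allyl by Claisen rearrangement and cross‑metathesis.
4. **8** is built from resorcinol: Ir‑catalysed C–H borylation and oxidation give the 1,3,5‑trioxygenated ring.
5. Ring order: both aromatic rings are in the fragments, the epoxide forms on the B fragment, and the pyranone ring forms last.

## Route

**Step 1**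
Reactants: 1 resorcinol
Product: 2 1,3‑bis(methoxymethoxy)benzene
Conditions: NaH, THF, 0 °C; then MOMCl, rt
Reagents that add atoms: MOMCl, ClCOC
Why: O‑alkylation gives acetals that survive Ir catalysis, organolithiums and base, and come off with mild acid.

**Step 2**
Reactants: 2
Product: 3 2‑[3,5‑bis(MOMO)phenyl]‑4,4,5,5‑tetramethyl‑1,3,2‑dioxaborolane
Conditions: B2pin2, [Ir(cod)OMe]2 (1.5 mol%), dtbpy (3 mol%), THF, 80 °C
Reagents that add atoms: B2pin2, CC1(C)OB(OC1(C)C)B1OC(C)(C)C(C)(C)O1
Why: sterically controlled Ir C–H borylation occurs only at C5, the one position meta to both OMOM groups, so it marks the site of the third oxygen.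

**Step 3**
Reactants: 3
Product: 4 3,5‑bis(MOMO)phenol
Conditions: 30% H2O2, 2 M NaOH, THF, 0 °C → rt; NH4Cl quench to pH 7
Reagents that add atoms: hydrogen peroxide, OO
Why: oxidative deborylation replaces C–B with C–O with retention, giving the protected phloroglucinol pattern.

**Step 4**
Reactants: 4
Product: 5 2‑bromo‑3,5‑bis(MOMO)phenol
Conditions: NBS (1.0 equiv), i‑Pr2NH (10 mol%), CH2Cl2, −78 → 0 °C
Reagents that add atoms: NBS, O=C1CCC(=O)N1Br
Why: amine‑mediated ortho‑bromination of a phenol; the two ortho carbons are equivalent, so there is no regiochemical choice, and the Br marks the future acylation carbon.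

**Step 5**
Reactants: 5
Product: 6 1‑(allyloxy)‑2‑bromo‑3,5‑bis(MOMO)benzene
Conditions: allyl bromide, K2CO3, acetone, 50 °C
Reagents that add atoms: allyl bromide, C=CCBr
Why: Williamson O‑allylation of the phenol.

**Step 6**
Reactants: 6
Product: 7 2‑allyl‑6‑bromo‑3,5‑bis(MOMO)phenol
Conditions: PhNEt2, 190 °C, sealed tube
Reagents that add atoms: none
Why: the aromatic Claisen [3,3] rearrangement must go to the only free ortho carbon, so the allyl group lands next to the phenolic oxygen (future C8). The free OH that results will become the ring oxygen.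

**Step 7**
Reactants: 7
Product: 8 6‑bromo‑3,5‑bis(MOMO)‑2‑(3‑methylbut‑2‑enyl)phenol
Conditions: 2‑methyl‑2‑butene (20 equiv), Hoveyda–Grubbs II (5 mol%), CH2Cl2, 40 °C
Reagents that add atoms: 2‑methyl‑2‑butene, CC=C(C)C
Why: cross‑metathesis converts the terminal allyl into prenyl, releasing propene.

**Step 8**
Reactants: 9 4‑bromophenol
Product: 10 1‑(allyloxy)‑4‑bromobenzene
Conditions: allyl bromide, K2CO3, acetone, reflux
Reagents that add atoms: allyl bromide, C=CCBr
Why: Williamson O‑allylation.

**Step 9**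
Reactants: 10
Product: 11 2‑allyl‑4‑bromophenol
Conditions: PhNEt2, 200 °C, sealed tube
Reagents that add atoms: none
Why: the Claisen rearrangement goes ortho because the para position is blocked by Br.

**Step 10**
Reactants: 11
Product: 12 4‑bromo‑2‑(3‑methylbut‑2‑enyl)phenol
Conditions: 2‑methyl‑2‑butene (20 equiv), Hoveyda–Grubbs II (5 mol%), CH2Cl2, 40 °C
Reagents that add atoms: 2‑methyl‑2‑butene, CC=C(C)C
Why: cross‑metathesis gives the 3'‑prenyl pattern of the B ring.

**Step 11**
Reactants: 12
Product: 13 4‑bromo‑1‑(MOMO)‑2‑prenylbenzene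
Conditions: NaH, THF, 0 °C; then MOMCl, rt
Reagents that add atoms: MOMCl, ClCOC
Why: the phenol must be masked before the titanium‑mediated epoxidation and the DIBAL reduction.

**Step 12**
Reactants: 13 and 14 methyl acrylate
Product: 15 methyl (E)‑3‑[4‑(MOMO)‑3‑prenylphenyl]acrylate
Conditions: Pd(OAc)2 (5 mol%), P(o‑tol)3 (10 mol%), Et3N, DMF, 100 °C
Reagents that add atoms: none (methyl acrylate is reactant 14)
Why: Mizoroki–Heck arylation of the acrylate gives the E‑cinnamate; the trisubstituted prenyl alkene is inert under these conditions.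

**Step 13**
Reactants: 15
Product: 16 (E)‑3‑[4‑(MOMO)‑3‑prenylphenyl]prop‑2‑en‑1‑ol
Conditions: DIBAL‑H (2.5 equiv), CH2Cl2, −78 °C; Rochelle salt work‑up
Reagents that add atoms: none
Why: 1,2‑reduction of the ester gives the allylic alcohol needed for Sharpless epoxidation.

**Step 14**
Reactants: 16
Product: 17 (2S,3S)‑[3‑(4‑MOMO‑3‑prenylphenyl)oxiran‑2‑yl]methanol
Conditions: Ti(OiPr)4 (10 mol%), L‑(+)‑DET (12 mol%), TBHP, 3 Å MS, CH2Cl2, −20 °C; basic brine work‑up
Reagents that add atoms: tert‑butyl hydroperoxide, CC(C)(C)OO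
Why: Sharpless asymmetric epoxidation is directed by the allylic alcohol, so the two isolated prenyl alkenes are untouched. L‑(+)‑DET gives the trans‑(2S,3S) epoxide, which fixes both future C2 and C3.

**Step 15**
Reactants: 17
Product: 18 (2R,3S)‑3‑(4‑MOMO‑3‑prenylphenyl)oxirane‑2‑carboxylic acid
Conditions: TEMPO (20 mol%), PhI(OAc)2 (2.5 equiv), MeCN/H2O 1:1, 0 °C → rt; NaHCO3 extraction; use crude
Reagents that add atoms: water, O (oxygen source for the acid)
Why: TEMPO/BAIB oxidises the primary alcohol to the acid without touching the alkenes or the epoxide stereocentres. The descriptor at C2 changes from S to R only because the CIP priorities change.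

**Step 16**
Reactants: 18
Product: 19 (2R,3S)‑N‑methoxy‑N‑methyl‑3‑(4‑MOMO‑3‑prenylphenyl)oxirane‑2‑carboxamide
Conditions: MeNHOMe·HCl, EDC·HCl, HOBt, Et3N, CH2Cl2, 0 °C → rt
Reagents that add atoms: N,O‑dimethylhydroxylamine hydrochloride, CNOC.Cl
Why: carbodiimide amide coupling gives the Weinreb amide, which stops at the ketone stage in the next step.

**Step 17 (late fragment coupling)**
Reactants: 8 and 19
Product: 20 (2R,3S)‑epoxy ketone, 2'‑hydroxy‑4',6'‑bis(MOMO)‑3'‑prenylphenyl ketone
Conditions: 8, n‑BuLi (2.2 equiv), THF, −78 °C, 45 min; then 19, −78 → −30 °C; sat. NH4Cl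
Reagents that add atoms: none
Why: the first equivalent of base forms the phenoxide and the second does Br/Li exchange, so the aryl anion sits exactly at the C–Br carbon ortho to the future ring oxygen. It adds to the Weinreb amide through a stable chelate, giving the aryl ketone with the epoxide and both stereocentres intact.

**Step 18**
Reactants: 20
Product: 21 protected (2R,3R)‑3‑hydroxyflavanone, 5,7,4'‑tris‑MOM, 8,3'‑diprenyl
Conditions: CSA (10 mol%), CH2Cl2, 0 °C → rt
Reagents that add atoms: none
Why: acid‑catalysed intramolecular opening of the epoxide by the only free phenol occurs 6‑endo at the benzylic carbon, which the p‑alkoxyaryl group activates, with inversion there. The Cα–O bond is untouched and becomes 3‑OH, so the (2R,3S)‑trans‑epoxide gives the 2,3‑trans (2R,3R) ring.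

**Step 19**
Reactants: 21
Product: 22 Lespedezaflavanone C
Conditions: 3 M aq. HCl/MeOH/THF (1:3:3), 40 °C, 5 h
Reagents that add atoms: none
Why: hydrolysis of the three aryl MOM acetals leaves the C2/C3 stereocentres untouched, since the trans arrangement is the stable one.

## Compound list
1 | resorcinol | Oc1cccc(O)c1 | starting material
2 | 1,3‑bis(methoxymethoxy)benzene | COCOc1cccc(OCOC)c1 | intermediate
3 | 3,5‑bis(MOMO)phenyl‑Bpin | COCOc1cc(OCOC)cc(B2OC(C)(C)C(C)(C)O2)c1 | intermediate
4 | 3,5‑bis(MOMO)phenol | COCOc1cc(O)cc(OCOC)c1 | intermediate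
5 | 2‑bromo‑3,5‑bis(MOMO)phenol | COCOc1cc(O)c(Br)c(OCOC)c1 | intermediate
6 | 1‑allyloxy‑2‑bromo‑3,5‑bis(MOMO)benzene | C=CCOc1cc(OCOC)cc(OCOC)c1Br | intermediate
7 | 2‑allyl‑6‑bromo‑3,5‑bis(MOMO)phenol | C=CCc1c(OCOC)cc(OCOC)c(Br)c1O | intermediate
8 | 6‑bromo‑3,5‑bis(MOMO)‑2‑prenylphenol | CC(C)=CCc1c(OCOC)cc(OCOC)c(Br)c1O | intermediate (A fragment)
9 | 4‑bromophenol | Oc1ccc(Br)cc1 | starting material
10 | 1‑allyloxy‑4‑bromobenzene | C=CCOc1ccc(Br)cc1 | intermediate
11 | 2‑allyl‑4‑bromophenol | C=CCc1cc(Br)ccc1O | intermediate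
12 | 4‑bromo‑2‑prenylphenol | CC(C)=CCc1cc(Br)ccc1O | intermediate
13 | 4‑bromo‑1‑(MOMO)‑2‑prenylbenzene | CC(C)=CCc1cc(Br)ccc1OCOC | intermediate
14 | methyl acrylate | C=CC(=O)OC | starting material
15 | methyl (E)‑3‑[4‑(MOMO)‑3‑prenylphenyl]acrylate | COC(=O)/C=C/c1ccc(OCOC)c(CC=C(C)C)c1 | intermediate
16 | (E)‑3‑[4‑(MOMO)‑3‑prenylphenyl]prop‑2‑en‑1‑ol | OC/C=C/c1ccc(OCOC)c(CC=C(C)C)c1 | intermediate
17 | (2S,3S)‑epoxy alcohol | OC[C@@H]1O[C@H]1c1ccc(OCOC)c(CC=C(C)C)c1 | intermediate
18 | (2R,3S)‑epoxy acid | OC(=O)[C@@H]1O[C@H]1c1ccc(OCOC)c(CC=C(C)C)c1 | intermediate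
19 | (2R,3S)‑epoxy Weinreb amide | CON(C)C(=O)[C@@H]1O[C@H]1c1ccc(OCOC)c(CC=C(C)C)c1 | intermediate (B fragment)
20 | (2R,3S)‑2'‑hydroxy epoxy ketone | CC(C)=CCc1c(OCOC)cc(OCOC)c(C(=O)[C@@H]3O[C@H]3c4ccc(OCOC)c(CC=C(C)C)c4)c1O | intermediate
21 | tris‑MOM (2R,3R)‑3‑hydroxyflavanone | CC(C)=CCc1cc([C@H]2Oc3c(CC=C(C)C)c(OCOC)cc(OCOC)c3C(=O)[C@@H]2O)ccc1OCOC | intermediate
22 | Lespedezaflavanone C | CC(C)=CCc1cc([C@H]2Oc3c(CC=C(C)C)c(O)cc(O)c3C(=O)[C@@H]2O)ccc1O | target

## Totals
Total steps: 19. Longest linear sequence: 12 (4‑bromophenol → 10 → 11 → 12 → 13 → 15 → 16 → 17 → 18 → 19 → 20 → 21 → 22).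

## Three steps most likely to fail
1. **Step 15 (glycidic acid formation).** The electron‑rich benzylic epoxy acid can open or decarboxylate.
   - Fallback: oxidise 17 to the epoxy aldehyde (SO3·py/DMSO, Et3N), add the aryl‑lithium from 8, then oxidise the carbinol to the ketone with Dess–Martin periodinane. This reaches 20 without any acid or Weinreb amide.
2. **Step 17 (coupling).** The hindered dianion may give poor conversion, or the epoxide may be attacked.
   - Fallback: convert 8 to the 2'‑hydroxyacetophenone (aryl anion plus N‑methoxy‑N‑methylacetamide) and do a Claisen–Schmidt condensation with the aldehyde from 13. Then set the stereocentres by Juliá–Colonna (poly‑L‑leucine) epoxidation of the 2'‑protected chalcone, instead of using the Sharpless epoxide.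
3. **Step 18 (cyclisation).** The phenol may attack the α‑carbon (5‑exo, aurone‑type products), MOM groups may be lost, or the benzylic centre may partly epimerise.
   - Fallback: open the epoxide reductively at Cα with SmI2 to the β‑hydroxy ketone, close the ring by Mitsunobu reaction with inversion to the (2S)‑flavanone, then hydroxylate C3 anti to the 2‑aryl group (LDA, Davis oxaziridine) to give the 2,3‑trans product.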